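The constants for making target and for losing it to substrate stand in a ratio of 2.59, and two chemists dispute what that ratio means in a flask where target is itself a reactant.

substrate 1.0 M; gas phase 200 mM (held); protic impurity 0.100 M; time 8.0 min

    dissolved gas + protic impurity → quenched reagent (k1 = 0.0286 M⁻¹ s⁻¹)
    gas phase ⇌ dissolved gas, rate k2*(csat - [dissolved gas]) (k2 = 0.0106 s⁻¹, csat = 200 mM)
    substrate + dissolved gas → target (k3 = 0.0114 M⁻¹ s⁻¹)
    substrate + target → side product (k4 = 0.00440 M⁻¹ s⁻¹)
    dissolved gas + target → over-reacted product (k5 = 0.0127 M⁻¹ s⁻¹)
    dissolved gas ⇌ dormant form (K6 = 1.7, k6 = 0.00102 s⁻¹)

- amount of target at 8.0 min, in percent of the substrate charged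
- the change that raises the amount of target at 8.0 min, in percent of the substrate charged most ("none" if none brings more than 2 percentage points) (Wednesday's / Thursday's / none)
- amount of target at 8.0 min, in percent of the substrate charged, after Thursday's

- Wednesday's: doubling the transfer coefficient of step 2, all else as stated
- Thursday's: doubling the saturation concentration of gas phase, all else as stated

- a species is counted by the substrate in it: one side product counts as two
- at the start none of the gas is dissolved
- run time (flask): 8.0 min

Both start from the dissolved gas. At the charged amounts, transfer in is balanced by transfer back, quenching and target formation near 0.0853 M, a quasi-steady level; both leave the dormant form aside, its constant 0.00102 s⁻¹ being smaller than 0.0106 s⁻¹.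

The supply side simply multiplies. Substrate meets that gas for 8.0 min, which gives 46.7% of the charge as target.

I hold the other view: target is consumed as it forms. Its pseudo-first-order loss constant, substrate and gas each times their constant, is 0.329 min⁻¹. The making rate divided by this loss constant is the balance level of target, the [target] at which making equals losing, here 17.7% of the charge, which is less than the supply count. The approach to it has a half-life of 2.11 min, shorter than the run, so I commit to 16.5%. I grant the supply side the first minutes, while [target] is far below the balance level and its losses are small.

The same division ranks the changes. Wednesday's lifts the level to 23.0%, and Thursday's to 29.6%, which is higher. So I pick Thursday's, but I give no figure for it: substrate's half-life against the doubled gas is 5.94 min, shorter than the run, which makes that level loose.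

The forecast, stepped by hand, gives the flask 14.9%, a lower figure than mine, and says that “side-product and over-reaction losses nearly balance formation”; it picks Thursday's, with 20.4%.

The simulation gives 14.7%, and 20.3% after Thursday's, whose gain of 5.6 percentage points exceeds the 3.1 points of Wednesday's. In the flask at 8.00 min, substrate at 52.2% and dissolved gas at 0.102 M move the balance level from 17.7% to 16.9%, and target, read at 14.7%, stands below it, so it is still made faster than lost. In the neighbour flask read at 15.0 min, substrate at 22.6% and dissolved gas at 0.129 M put the level at 12.6%, and target there stands above it, at 14.8%.

The numbers of this flask stand for no real mixture.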